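## Analysis of the target

The target 33 is a trans-α,β-dibenzyl-γ-butyrolactone (oxolan-2-one, C3 R and C4 R) in which each benzyl group is itself a dimeric phenylpropanoid. The C4 benzyl group carries ring B, the benzo ring of a 2,3-dihydrobenzofuran with ring E (4-hydroxy-3-methoxyphenyl) at C2 and CH2OH at C3 in a trans (2S,3R) arrangement. The C3 benzyl group carries ring A, which has a free phenol ortho to an open chain: C2' (S, bonded to ring A and CH2OH) joined to the carbinol carbon C1' (S, bonded to ring D and OH), the anti diastereomer. The open chain and the dihydrobenzofuran share the connectivity aryl–C(O)–C(CH2OH)–aryl, but they differ in absolute configuration at the carbon bearing CH2OH, so the six stereocentres fall into three pairs that cannot relay information to each other. The sensitive groups are three phenols, a p-hydroxybenzylic carbinol, the benzylic C2–O bond of the dihydrobenzofuran and an epimerisable lactone. The carbinol ionises easily to a quinone methide; under acid the ring A phenol would close onto C1' to give a second dihydrobenzofuran, and under hydrogen the C1'–O bond can be cleaved. The difficulty is therefore absolute and relative control in the acyclic C1'/C2' pair, with no ring to lean on, while the chain is kept open to the end. The strategy rests on C1' and C2': two adjacent carbons that carry an oxygen which can come from boron, two different aryl groups (rings D and A) and a CH2O arm, which is the pattern of a 3-oxypropenyl boron compound that has taken up two aryl groups across its double bond.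

## Retrosynthetic reasoning

Abbreviations used throughout: Bn = benzyl, TBS = tert-butyldimethylsilyl.

**Protecting groups (33 ⇐ 32 ⇐ 31).** The three phenols are carried as benzyl ethers and the three hydroxyls as TBS ethers. The silyl groups leave first, under buffered fluoride, while the phenols are still capped and neither a quinone methide nor closure of the ring A oxygen onto C1' is possible. The benzyl ethers leave last, by neutral hydrogenolysis, so that 33 never meets acid.

**Lactone C3–CH2 bond (31 ⇐ 30 + 17).** The bond between C3 of the lactone and the benzylic carbon of ring A is cut. This divides the molecule into its two halves, and the forward alkylation of enolate 30 (from lactone 29) with bromide 17 sets C3 trans to the existing C4 substituent by 1,2-induction. A cut at C4–CH2 would offer no such control.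

**Lactone ring (29 ⇐ 28 ⇐ 27 ⇐ 26 ⇐ 24 + 25).** The four lactone carbons come from dimethyl succinate 25 by Stobbe condensation with aldehyde 24. Asymmetric hydrogenation of half-ester 26 sets C4. Chemoselective reduction of the ester of 27 and not of its acid decides which carbonyl survives, so that the arylmethyl group ends up β to the lactone carbonyl in 29 (via hydroxy acid 28).

**Ring A/ring D half (17 ⇐ 16 ⇐ 15 ⇐ 14 ⇐ 13).** Only functional-group changes separate 17 from boronate 13. The aryl ester is the latent benzylic bromide, and boron is the latent carbinol oxygen, replaced with retention.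

**Key disconnection (13 ⇐ 12 + 10; 12 ⇐ 11 + 5; 11 ⇐ 7).** The C1'–ring D and C2'–ring A bonds are cut together. This is the only cut that creates both stereocentres of the acyclic pair and both aryl–carbon bonds in one operation from three achiral pieces: the (Z)-alkenyl boronate 5, aryllithium 11 (from bromide 7) and triflate 10. In the forward direction ring D must shift from boron to carbon in ate complex 12 while palladium delivers ring A to the neighbouring carbon. The anti addition across the Z alkene gives the anti pair, and the chiral ligand on palladium gives the absolute sense. Boron carries the hindered diol 2 and not a simpler glycol, because β-substituted alkenyl boronates of small diols tend to transfer their alkenyl group directly to palladium. The ate complex 12 carries no stereochemical information of its own, so it is made once, in one batch, and divided.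

**Ring B/ring E half (24 ⇐ 23 ⇐ 22 ⇐ 21 ⇐ 20 ⇐ 19).** The O1–C2 bond of the dihydrobenzofuran is cut, which opens 21 to the bisphenol 20. This reveals that the closed half is the open half with the opposite sense at the CH2O-bearing carbon. Compound 19 is therefore the mirror image of 14 and is made from a second portion of the same ate complex 12 and triflate 10 with the mirror-image ligand, via boronate 18. The forward closure runs through a quinone methide and converges on the trans ring, so only the C3 configuration has to come from the coupling.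

**Building blocks.** Boronate 5 comes from silyl ether 3 and diol 2 (from dione 1) through catechol boronate 4. Bromide 7 comes from phenol 6. Triflate 10 comes from ester 8 via monobenzyl ether 9.

## Alternatives that were turned down

**Alternative 1:** The disconnection is at the two ring C–O bonds of the lactone. A cyclobutanone A1 that already carries the dihydrobenzofuran would be oxidised by a Baeyer–Villiger monooxygenase (with a cofactor-recycling enzyme) to the (R)-lactone A2, with oxygen inserted next to one of the two diastereotopic methylene groups.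
- For it: the C4 stereocentre would come from one catalytic step under neutral aqueous conditions that even free phenols tolerate. On that centre it is shorter than the Stobbe condensation, hydrogenation and reduction used here (24 to 29, three steps), and equally selective in principle.
- Against it: A1 has to be built first, by a [2+2] ketene cycloaddition and dehalogenation sequence, which gives back the steps saved. A large, lipophilic, poorly water-soluble substrate must also fit an enzyme pocket evolved for small ketones.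
- Comparison: the enzyme step fixes one stereocentre of six and leaves the acyclic C1'/C2' pair and the dihydrobenzofuran untouched. The chosen strategy puts its central step on the acyclic pair, where two C–C bonds and two stereocentres form at once, and pays for the lactone with routine chemistry.

**Alternative 2:** The disconnection is at the C3–C3a bond of the dihydrobenzofuran and at the C–O bond of its CH2O arm. An aryl radical generated with Bu3SnH from the iodide A3, an enantioenriched 1-arylallyl aryl ether, would cyclise 5-exo onto its vinyl group, and a nitroxide would capture the primary radical to give A4.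
- For it: the C2 configuration would be fixed by a routine enantioselective step before A3 is assembled, the cyclisation is fast and regioselective, and the arm arrives oxidised. On the origin of the C2 configuration it is stronger than the chosen route, because it does not depend on a palladium step at the edge of its scope.
- Against it: the C3 configuration is set under kinetic control by the C2 aryl group alone. Bu3SnH competes with the nitroxide for the primary radical and also reduces the nitroxide. The iodide must react in the presence of the bromide. The N–O bond must be cleaved later, and tin is used stoichiometrically.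
- Comparison: it makes only the closed half. The chosen coupling makes the closed and the open half from the same pieces by changing the hand of the ligand, and it reaches the trans ring by a closure under thermodynamic bias.

**Alternative 3:** The disconnection is at the O1–C2 bond of the dihydrobenzofuran. A mixture of both carbinol epimers of the diol A5 would be treated with catalytic camphor-10-sulfonic acid, and the ring B phenol would add to the benzylic cation (quinone methide) to give the trans ring A6.
- For it: the closure is stereoconvergent, so no control at the carbinol is needed, and it is mild and well understood. On the ring closure itself it is as strong as anything in the chosen route, which in fact ends its closed half with the same kind of closure (step 14).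
- Against it: as a central idea it presupposes an enantioselective source of the CH2O-bearing centre of A5, which is the hard part. Its convergence is also of no use for the open half, where the carbinol configuration must be defined and the ring must stay open.
- Comparison: the chosen strategy supplies exactly what this one lacks, namely the enantioselective construction of the aryl–C–C–aryl unit with a defined carbinol, and uses the closure only as a downstream step.

Key step: step 7

Assumption: the hand of the chiral ligand in step 19 is assigned by analogy with the parent reaction and would be confirmed on 27, while the sense of induction in steps 7 and 12 is not assigned in advance and would be established on 14; both antipodes of each ligand are sold, so the assignment only decides which one is used.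

## Route

Step 1
Reactants: 1 acenaphthylene-1,2-dione
Product: 2 cis-1,2-dimethyl-1,2-dihydroacenaphthylene-1,2-diol (meso)
Conditions: AlMe3 (3 equiv), toluene, 0 °C to rt; H2O quench; recrystallisation
Reagents that add atoms: trimethylaluminium, C[Al](C)C
Why: Twofold 1,2-addition of a methylaluminium reagent to the 1,2-dione; the second methyl group should enter anti to the bulky aluminium alkoxide on the neighbouring carbon, which places the two oxygens cis, and crystallisation removes any trans diol.

Step 2
Reactants: 3 tert-butyl(dimethyl)(prop-2-yn-1-yloxy)silane; 2 cis-1,2-dimethyl-1,2-dihydroacenaphthylene-1,2-diol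
Product: 5 (Z)-3-(TBS-oxy)prop-1-enylboronic acid cis-1,2-dimethylacenaphthene-1,2-diyl ester, via catechol boronate 4 (not isolated)
Conditions: catecholborane (1.0 equiv), 3 (1.2 equiv), [Rh(cod)Cl]2 (1.5 mol%), P(i-Pr)3 (6 mol%), Et3N (1 equiv), cyclohexane, rt; then 2 (1.0 equiv), rt
Reagents that add atoms: catecholborane, B1Oc2ccccc2O1
Why: Rhodium-catalysed trans-hydroboration of a terminal alkyne, which runs through a rhodium vinylidene and so places boron cis to the chain on the new alkene; the labile catechol ester then exchanges with the chelating cis diol 2 (transesterification).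

Step 3
Reactants: 6 4-bromo-2-methoxyphenol
Product: 7 1-(benzyloxy)-4-bromo-2-methoxybenzene
Conditions: BnBr, K2CO3, DMF, rt
Reagents that add atoms: benzyl bromide, BrCc1ccccc1
Why: Williamson ether synthesis on the phenoxide.

Step 4
Reactants: 8 methyl 3,4-dihydroxy-5-methoxybenzoate
Product: 9 methyl 4-(benzyloxy)-3-hydroxy-5-methoxybenzoate
Conditions: BnBr (1.0 equiv), Li2CO3 (1.1 equiv), DMF, 40 °C
Reagents that add atoms: benzyl bromide, BrCc1ccccc1
Why: Regioselective Williamson etherification; the 4-hydroxyl para to the ester is the most acidic, so a weak base in slight excess forms and alkylates only that phenoxide.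

Step 5
Reactants: 9 methyl 4-(benzyloxy)-3-hydroxy-5-methoxybenzoate
Product: 10 methyl 4-(benzyloxy)-3-methoxy-5-(trifluoromethylsulfonyloxy)benzoate
Conditions: Tf2O (1.1 equiv), pyridine, CH2Cl2, 0 °C
Reagents that add atoms: triflic anhydride, O=S(=O)(OS(=O)(=O)C(F)(F)F)C(F)(F)F
Why: O-Sulfonylation of the remaining phenol gives the aryl triflate needed for a cationic arylpalladium intermediate.

Step 6
Reactants: 7 1-(benzyloxy)-4-bromo-2-methoxybenzene; 5 (Z)-alkenyl boronate of diol 2
Product: 12 lithium [4-(benzyloxy)-3-methoxyphenyl][(Z)-3-(TBS-oxy)prop-1-enyl](cis-1,2-dimethylacenaphthene-1,2-diolato)borate, via aryllithium 11 (not isolated)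
Conditions: 7 (1.0 equiv), t-BuLi (2.0 equiv), Et2O, −78 °C; 5 (1.0 equiv), −78 °C to rt; evaporate and dry in vacuo under argon; taken up in THF as a stock solution (one batch, divided between steps 7 and 12 on the same day)
Reagents that add atoms: tert-butyllithium, [Li]C(C)(C)C
Why: Bromine–lithium exchange (the second equivalent of t-BuLi destroys the t-BuBr formed) gives aryllithium 11, which adds to the vacant orbital on boron of 5 to give the four-coordinate boron ate complex 12; such lithium borates should be stable under argon once the ether is removed, so one batch can be divided, and the LiBr that stays with the solid is dealt with by KOTf in the couplings.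

Step 7
Reactants: 12 lithium boron ate complex; 10 aryl triflate
Product: 13 methyl 4-(benzyloxy)-3-[(1S,2S)-1-[4-(benzyloxy)-3-methoxyphenyl]-3-(TBS-oxy)-1-borylpropan-2-yl]-5-methoxybenzoate as the boronic ester of diol 2
Conditions: 12 (1.0 equiv, THF stock solution), 10 (1.1 equiv), Pd(OAc)2 (3 mol%), 1,1'-bis(diphenylphosphino)-2,2'-bis[α-(dimethylamino)benzyl]ferrocene (Mandyphos, 3.6 mol%, used as whichever enantiomer delivers the (1S,2S) boronate), KOTf (2 equiv), THF, 40–60 °C
Reagents that add atoms: none
Why: Palladium-catalysed conjunctive cross-coupling of an alkenylboron ate complex with an aryl triflate, the closest known reaction type being this same coupling with β-substituted alkenyl boronates of hindered diols. Zerovalent palladium inserts into the C–OTf bond of 10; the cationic divalent arylpalladium binds the alkene of 12, which triggers the 1,2-shift of ring D from boron to C1' on the face opposite palladium, and reductive elimination then joins ring A to C2' with retention. No ring is closed. Both stereocentres arise here: the anti relation follows from the stereospecific anti addition of the two aryl groups across the Z alkene, and the absolute configuration from the alkene face that the chiral ferrocenyl bisphosphine lets palladium bind. The step needs the metallate shift to win over direct transmetallation (the Suzuki–Miyaura product), which the bulky acenaphthene diol on boron secures; it needs aryl and not oxygen to migrate, which the electron-rich ring D ensures; and it needs reductive elimination to outrun β-hydride and β-silyloxy elimination from the alkylpalladium, which the wide-bite-angle bisphosphine favours. KOTf removes, as KBr, the bromide carried over with 12 from step 6, which would otherwise occupy the cationic palladium. The two boron epimers of 12 converge on the same product.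

Step 8
Reactants: 13 boronic ester
Product: 14 methyl 4-(benzyloxy)-3-[(1S,2S)-1-[4-(benzyloxy)-3-methoxyphenyl]-3-(TBS-oxy)-1-hydroxypropan-2-yl]-5-methoxybenzoate
Conditions: NaBO3·4H2O (5 equiv), THF/H2O (1:1), rt
Reagents that add atoms: sodium perborate tetrahydrate, [Na+].[O-]OB=O.O.O.O.O
Why: Oxidation of the C–B bond; peroxide adds to boron and C1' migrates from boron to oxygen with retention, so the (1S) carbinol keeps the configuration of the boronate; perborate is mild enough to spare the methyl ester and the silyl ether, and diol 2 is recovered.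

Step 9
Reactants: 14 secondary alcohol
Product: 15 methyl 4-(benzyloxy)-3-[(1S,2S)-1-[4-(benzyloxy)-3-methoxyphenyl]-1,3-bis(TBS-oxy)propan-2-yl]-5-methoxybenzoate
Conditions: TBSOTf (1.3 equiv), 2,6-lutidine (2 equiv), CH2Cl2, −78 to 0 °C
Reagents that add atoms: tert-butyldimethylsilyl triflate, CC(C)(C)[Si](C)(C)OS(=O)(=O)C(F)(F)F
Why: Silylation of the hindered benzylic alcohol under base-buffered conditions, so the carbinol does not ionise; the ether shields C1'–O through bromination and enolate chemistry.

Step 10
Reactants: 15 bis-silyl ether ester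
Product: 16 {4-(benzyloxy)-3-[(1S,2S)-1-[4-(benzyloxy)-3-methoxyphenyl]-1,3-bis(TBS-oxy)propan-2-yl]-5-methoxyphenyl}methanol
Conditions: i-Bu2AlH (2.5 equiv), CH2Cl2, −78 to 0 °C; aq. KNaC4H4O6
Reagents that add atoms: none
Why: Hydride reduction of the aryl ester to the benzylic alcohol; silyl and benzyl ethers are inert to the aluminium hydride.

Step 11
Reactants: 16 benzylic alcohol
Product: 17 4-(benzyloxy)-3-[(1S,2S)-1-[4-(benzyloxy)-3-methoxyphenyl]-1,3-bis(TBS-oxy)propan-2-yl]-5-methoxybenzyl bromide
Conditions: CBr4 (1.3 equiv), PPh3 (1.3 equiv), CH2Cl2, 0 °C; short silica plug, used at once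
Reagents that add atoms: carbon tetrabromide, BrC(Br)(Br)Br
Why: Appel reaction; the neutral conditions convert the only free hydroxyl into the bromide without touching the silyl ethers.

Step 12
Reactants: 12 lithium boron ate complex (second portion of the batch from step 6); 10 aryl triflate
Product: 19 methyl 4-(benzyloxy)-3-[(1R,2R)-1-[4-(benzyloxy)-3-methoxyphenyl]-3-(TBS-oxy)-1-hydroxypropan-2-yl]-5-methoxybenzoate, via mirror-image boronate 18 (not isolated)
Conditions: 12 (1.0 equiv, THF stock solution), 10 (1.1 equiv), Pd(OAc)2 (3 mol%), 1,1'-bis(diphenylphosphino)-2,2'-bis[α-(dimethylamino)benzyl]ferrocene (Mandyphos, 3.6 mol%, the enantiomer that delivers 18), KOTf (2 equiv), THF, 40–60 °C; then NaBO3·4H2O (5 equiv), THF/H2O, rt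
Reagents that add atoms: sodium perborate tetrahydrate, [Na+].[O-]OB=O.O.O.O.O
Why: The same conjunctive cross-coupling as in step 7 with the mirror-image ligand, which turns palladium to the other alkene face and gives the (1R,2R) boronate 18; oxidation in the same flask replaces boron by oxygen with retention.

Step 13
Reactants: 19 mirror-image alcohol
Product: 20 methyl 4-hydroxy-3-[(1R,2R)-3-(TBS-oxy)-1-hydroxy-1-(4-hydroxy-3-methoxyphenyl)propan-2-yl]-5-methoxybenzoate
Conditions: H2 (1 atm), Pd/C (10%), EtOAc, rt, stopped at full conversion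
Reagents that add atoms: none
Why: Hydrogenolysis of both aryl benzyl ethers; in a neutral aprotic solvent the O–CH2Ph bonds are cleaved well before the benzylic C–OH bond, and the ester and silyl ether are inert.

Step 14
Reactants: 20 bisphenol
Product: 21 methyl (2S,3R)-3-[(TBS-oxy)methyl]-2-(4-hydroxy-3-methoxyphenyl)-7-methoxy-2,3-dihydro-1-benzofuran-5-carboxylate
Conditions: (1S)-(+)-camphor-10-sulfonic acid (10 mol%), 4 Å molecular sieves, CH2Cl2 (dilute), 0 °C to rt
Reagents that add atoms: none
Why: Acid ionises the p-hydroxybenzylic alcohol to a quinone methide, and the ring B phenol adds to it in a 5-exo-trig closure that forms O1–C2; the trans ring results because ring E and the CH2O arm avoid eclipsing and the closure is reversible, while C3 is not touched and keeps the configuration set in step 12.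

Step 15
Reactants: 21 phenol
Product: 22 methyl (2S,3R)-2-[4-(benzyloxy)-3-methoxyphenyl]-3-[(TBS-oxy)methyl]-7-methoxy-2,3-dihydro-1-benzofuran-5-carboxylate
Conditions: BnBr, K2CO3, DMF, rt
Reagents that add atoms: benzyl bromide, BrCc1ccccc1
Why: Williamson ether synthesis; capping the ring E phenol prevents reopening to the quinone methide and O-alkylation in step 21.

Step 16
Reactants: 22 ester
Product: 23 {(2S,3R)-2-[4-(benzyloxy)-3-methoxyphenyl]-3-[(TBS-oxy)methyl]-7-methoxy-2,3-dihydro-1-benzofuran-5-yl}methanol
Conditions: i-Bu2AlH (2.5 equiv), CH2Cl2, −78 to 0 °C; aq. KNaC4H4O6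
Reagents that add atoms: none
Why: Hydride reduction of the aryl ester to the benzylic alcohol.

Step 17
Reactants: 23 benzylic alcohol
Product: 24 (2S,3R)-2-[4-(benzyloxy)-3-methoxyphenyl]-3-[(TBS-oxy)methyl]-7-methoxy-2,3-dihydro-1-benzofuran-5-carbaldehyde
Conditions: MnO2 (activated, excess), CH2Cl2, rt
Reagents that add atoms: none
Why: Selective oxidation of an electron-rich benzylic alcohol to the aldehyde without over-oxidation.

Step 18
Reactants: 24 aldehyde; 25 dimethyl succinate
Product: 26 (3E)-4-{(2S,3R)-2-[4-(benzyloxy)-3-methoxyphenyl]-3-[(TBS-oxy)methyl]-7-methoxy-2,3-dihydro-1-benzofuran-5-yl}-3-(methoxycarbonyl)but-3-enoic acid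
Conditions: 25 (2 equiv), KOt-Bu (1.5 equiv), t-BuOH/THF, rt to 45 °C; 1 M HCl to pH 3, 0 °C
Reagents that add atoms: none
Why: Stobbe condensation; the succinate enolate adds to the aldehyde, the alkoxide closes to a lactone ester, and E1cB ring opening gives the arylidene half-ester with the ester on the alkene carbon, mainly as the E isomer (either isomer serves in step 19).

Step 19
Reactants: 26 arylidene half-ester
Product: 27 (3R)-4-{(2S,3R)-2-[4-(benzyloxy)-3-methoxyphenyl]-3-[(TBS-oxy)methyl]-7-methoxy-2,3-dihydro-1-benzofuran-5-yl}-3-(methoxycarbonyl)butanoic acid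
Conditions: H2 (5 bar), [Rh(cod){1,2-bis((2S,5S)-2,5-diethylphospholan-1-yl)benzene}]BF4 (1 mol%), NaOMe (10 mol%), MeOH, rt
Reagents that add atoms: none
Why: Rhodium-bisphospholane asymmetric hydrogenation of an itaconate-type half-ester; the carboxylate and the alkene chelate the cationic rhodium and the ligand decides the face, which sets the future C4 as R; the homogeneous catalyst leaves the benzyl ethers and the benzylic C–O bonds alone.

Step 20
Reactants: 27 succinate half-ester
Product: 29 (4R)-4-({(2S,3R)-2-[4-(benzyloxy)-3-methoxyphenyl]-3-[(TBS-oxy)methyl]-7-methoxy-2,3-dihydro-1-benzofuran-5-yl}methyl)oxolan-2-one, via hydroxy acid 28 (not isolated)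
Conditions: LiBH4 (3 equiv), THF, 0 °C to rt; 1 M HCl to pH 3, 0 °C; then pyridinium p-toluenesulfonate (5 mol%), CH2Cl2, rt
Reagents that add atoms: none
Why: Chemoselective borohydride reduction; the acid is first deprotonated and the lithium carboxylate resists hydride while the methyl ester is reduced, and the γ-hydroxy acid 28 lactonises on acidification, which places the arylmethyl group β to the carbonyl without touching the stereocentre.

Step 21
Reactants: 29 lactone; 17 benzylic bromide
Product: 31 (3R,4R)-3-{4-(benzyloxy)-3-[(1S,2S)-1-[4-(benzyloxy)-3-methoxyphenyl]-1,3-bis(TBS-oxy)propan-2-yl]-5-methoxybenzyl}-4-({(2S,3R)-2-[4-(benzyloxy)-3-methoxyphenyl]-3-[(TBS-oxy)methyl]-7-methoxy-2,3-dihydro-1-benzofuran-5-yl}methyl)oxolan-2-one, via lithium enolate 30 (not isolated)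
Conditions: LiN(SiMe3)2 (1.1 equiv), THF, −78 °C; 17 (1.2 equiv), −78 to −30 °C
Reagents that add atoms: none
Why: Alkylation of a β-substituted γ-butyrolactone enolate; the bromide approaches the planar enolate on the face away from the C4 substituent (1,2-induction), which gives the trans (3R,4R) lactone, also the more stable isomer.

Step 22
Reactants: 31 fully protected lactone
Product: 32 (3R,4R)-3-{4-(benzyloxy)-3-[(1S,2S)-1-[4-(benzyloxy)-3-methoxyphenyl]-1,3-dihydroxypropan-2-yl]-5-methoxybenzyl}-4-({(2S,3R)-2-[4-(benzyloxy)-3-methoxyphenyl]-3-(hydroxymethyl)-7-methoxy-2,3-dihydro-1-benzofuran-5-yl}methyl)oxolan-2-one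
Conditions: HF·pyridine, pyridine, THF, 0 °C to rt
Reagents that add atoms: none
Why: Fluoride cleavage of the three silyl ethers; with excess pyridine the medium is only weakly acidic, the phenols are still benzylated so neither a quinone methide nor ring closure onto C1' can occur, and the lactone is not attacked.

Step 23
Reactants: 32 tribenzyl ether
Product: 33 (3R,4R)-3-{3-[(1S,2S)-1,3-dihydroxy-1-(4-hydroxy-3-methoxyphenyl)propan-2-yl]-4-hydroxy-5-methoxybenzyl}-4-{[(2S,3R)-2-(4-hydroxy-3-methoxyphenyl)-3-(hydroxymethyl)-7-methoxy-2,3-dihydro-1-benzofuran-5-yl]methyl}oxolan-2-one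
Conditions: H2 (1 atm), Pd/C (10%), EtOAc/THF, rt, stopped at full conversion
Reagents that add atoms: none
Why: Hydrogenolysis of the three aryl benzyl ethers under neutral conditions; the O–CH2Ph bonds should be cleaved faster than the secondary benzylic C–OH bond and the C2–O bond of the dihydrobenzofuran, and the absence of acid keeps the ring A phenol from closing onto C1'.

## Compound list

1 | acenaphthylene-1,2-dione | O=C1C(=O)c2cccc3cccc1c23 | starting material
2 | cis-1,2-dimethyl-1,2-dihydroacenaphthylene-1,2-diol (meso) | C[C@]1(O)c2cccc3cccc(c23)[C@@]1(C)O | intermediate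
3 | tert-butyl(dimethyl)(prop-2-yn-1-yloxy)silane | C#CCO[Si](C)(C)C(C)(C)C | starting material
4 | 2-[(Z)-3-(TBS-oxy)prop-1-enyl]-1,3,2-benzodioxaborole (formed in the flask, not isolated) | CC(C)(C)[Si](C)(C)OC/C=C\B1Oc2ccccc2O1 | intermediate
5 | (Z)-3-(TBS-oxy)prop-1-enylboronic acid cis-1,2-dimethylacenaphthene-1,2-diyl ester | CC(C)(C)[Si](C)(C)OC/C=C\B1O[C@@]2(C)c3cccc4cccc(c34)[C@@]2(C)O1 | intermediate
6 | 4-bromo-2-methoxyphenol | COc1cc(Br)ccc1O | starting material
7 | 1-(benzyloxy)-4-bromo-2-methoxybenzene | COc1cc(Br)ccc1OCc1ccccc1 | intermediate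
8 | methyl 3,4-dihydroxy-5-methoxybenzoate | COC(=O)c1cc(O)c(O)c(OC)c1 | starting material
9 | methyl 4-(benzyloxy)-3-hydroxy-5-methoxybenzoate | COC(=O)c1cc(O)c(OCc2ccccc2)c(OC)c1 | intermediate
10 | methyl 4-(benzyloxy)-3-methoxy-5-(trifluoromethylsulfonyloxy)benzoate | COC(=O)c1cc(OC)c(OCc2ccccc2)c(OS(=O)(=O)C(F)(F)F)c1 | intermediate
11 | [4-(benzyloxy)-3-methoxyphenyl]lithium (formed in the flask, not isolated) | [Li]c1ccc(OCc2ccccc2)c(OC)c1 | intermediate
12 | lithium [4-(benzyloxy)-3-methoxyphenyl][(Z)-3-(TBS-oxy)prop-1-enyl](cis-1,2-dimethylacenaphthene-1,2-diolato)borate, both boron epimers (solvent-free solid under argon, used as a THF stock solution) | [Li+].COc1cc([B-]2(/C=C\CO[Si](C)(C)C(C)(C)C)O[C@@]3(C)c4cccc5cccc(c45)[C@@]3(C)O2)ccc1OCc1ccccc1 | intermediate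
13 | methyl 4-(benzyloxy)-3-[(1S,2S)-1-[4-(benzyloxy)-3-methoxyphenyl]-3-(TBS-oxy)-1-borylpropan-2-yl]-5-methoxybenzoate, boron as the cyclic ester of diol 2 | COc1cc([C@@H](B2O[C@@]3(C)c4cccc5cccc(c45)[C@@]3(C)O2)[C@H](CO[Si](C)(C)C(C)(C)C)c2cc(C(=O)OC)cc(OC)c2OCc2ccccc2)ccc1OCc1ccccc1 | intermediate
14 | methyl 4-(benzyloxy)-3-[(1S,2S)-1-[4-(benzyloxy)-3-methoxyphenyl]-3-(TBS-oxy)-1-hydroxypropan-2-yl]-5-methoxybenzoate | COc1cc([C@@H](O)[C@H](CO[Si](C)(C)C(C)(C)C)c2cc(C(=O)OC)cc(OC)c2OCc2ccccc2)ccc1OCc1ccccc1 | intermediate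
15 | methyl 4-(benzyloxy)-3-[(1S,2S)-1-[4-(benzyloxy)-3-methoxyphenyl]-1,3-bis(TBS-oxy)propan-2-yl]-5-methoxybenzoate | COc1cc([C@@H](O[Si](C)(C)C(C)(C)C)[C@H](CO[Si](C)(C)C(C)(C)C)c2cc(C(=O)OC)cc(OC)c2OCc2ccccc2)ccc1OCc1ccccc1 | intermediate
16 | {4-(benzyloxy)-3-[(1S,2S)-1-[4-(benzyloxy)-3-methoxyphenyl]-1,3-bis(TBS-oxy)propan-2-yl]-5-methoxyphenyl}methanol | COc1cc([C@@H](O[Si](C)(C)C(C)(C)C)[C@H](CO[Si](C)(C)C(C)(C)C)c2cc(CO)cc(OC)c2OCc2ccccc2)ccc1OCc1ccccc1 | intermediate
17 | 4-(benzyloxy)-3-[(1S,2S)-1-[4-(benzyloxy)-3-methoxyphenyl]-1,3-bis(TBS-oxy)propan-2-yl]-5-methoxybenzyl bromide | COc1cc([C@@H](O[Si](C)(C)C(C)(C)C)[C@H](CO[Si](C)(C)C(C)(C)C)c2cc(CBr)cc(OC)c2OCc2ccccc2)ccc1OCc1ccccc1 | intermediate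
18 | (1R,2R) mirror image of boronic ester 13 (formed in the flask, not isolated) | COc1cc([C@H](B2O[C@@]3(C)c4cccc5cccc(c45)[C@@]3(C)O2)[C@@H](CO[Si](C)(C)C(C)(C)C)c2cc(C(=O)OC)cc(OC)c2OCc2ccccc2)ccc1OCc1ccccc1 | intermediate
19 | methyl 4-(benzyloxy)-3-[(1R,2R)-1-[4-(benzyloxy)-3-methoxyphenyl]-3-(TBS-oxy)-1-hydroxypropan-2-yl]-5-methoxybenzoate | COc1cc([C@H](O)[C@@H](CO[Si](C)(C)C(C)(C)C)c2cc(C(=O)OC)cc(OC)c2OCc2ccccc2)ccc1OCc1ccccc1 | intermediate
20 | methyl 4-hydroxy-3-[(1R,2R)-3-(TBS-oxy)-1-hydroxy-1-(4-hydroxy-3-methoxyphenyl)propan-2-yl]-5-methoxybenzoate | COc1cc([C@H](O)[C@@H](CO[Si](C)(C)C(C)(C)C)c2cc(C(=O)OC)cc(OC)c2O)ccc1O | intermediate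
21 | methyl (2S,3R)-3-[(TBS-oxy)methyl]-2-(4-hydroxy-3-methoxyphenyl)-7-methoxy-2,3-dihydro-1-benzofuran-5-carboxylate | COC(=O)c1cc(OC)c2c(c1)[C@H](CO[Si](C)(C)C(C)(C)C)[C@@H](c1ccc(O)c(OC)c1)O2 | intermediate
22 | methyl (2S,3R)-2-[4-(benzyloxy)-3-methoxyphenyl]-3-[(TBS-oxy)methyl]-7-methoxy-2,3-dihydro-1-benzofuran-5-carboxylate | COC(=O)c1cc(OC)c2c(c1)[C@H](CO[Si](C)(C)C(C)(C)C)[C@@H](c1ccc(OCc3ccccc3)c(OC)c1)O2 | intermediate
23 | {(2S,3R)-2-[4-(benzyloxy)-3-methoxyphenyl]-3-[(TBS-oxy)methyl]-7-methoxy-2,3-dihydro-1-benzofuran-5-yl}methanol | OCc1cc(OC)c2c(c1)[C@H](CO[Si](C)(C)C(C)(C)C)[C@@H](c1ccc(OCc3ccccc3)c(OC)c1)O2 | intermediate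
24 | (2S,3R)-2-[4-(benzyloxy)-3-methoxyphenyl]-3-[(TBS-oxy)methyl]-7-methoxy-2,3-dihydro-1-benzofuran-5-carbaldehyde | O=Cc1cc(OC)c2c(c1)[C@H](CO[Si](C)(C)C(C)(C)C)[C@@H](c1ccc(OCc3ccccc3)c(OC)c1)O2 | intermediate
25 | dimethyl succinate | COC(=O)CCC(=O)OC | starting material
26 | (3E)-4-{(2S,3R)-2-[4-(benzyloxy)-3-methoxyphenyl]-3-[(TBS-oxy)methyl]-7-methoxy-2,3-dihydro-1-benzofuran-5-yl}-3-(methoxycarbonyl)but-3-enoic acid | OC(=O)C/C(C(=O)OC)=C\c1cc(OC)c2c(c1)[C@H](CO[Si](C)(C)C(C)(C)C)[C@@H](c1ccc(OCc3ccccc3)c(OC)c1)O2 | intermediate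
27 | (3R)-4-{(2S,3R)-2-[4-(benzyloxy)-3-methoxyphenyl]-3-[(TBS-oxy)methyl]-7-methoxy-2,3-dihydro-1-benzofuran-5-yl}-3-(methoxycarbonyl)butanoic acid | OC(=O)C[C@H](C(=O)OC)Cc1cc(OC)c2c(c1)[C@H](CO[Si](C)(C)C(C)(C)C)[C@@H](c1ccc(OCc3ccccc3)c(OC)c1)O2 | intermediate
28 | (3R)-4-{(2S,3R)-2-[4-(benzyloxy)-3-methoxyphenyl]-3-[(TBS-oxy)methyl]-7-methoxy-2,3-dihydro-1-benzofuran-5-yl}-3-(hydroxymethyl)butanoic acid (formed in the flask, not isolated) | OC(=O)C[C@H](CO)Cc1cc(OC)c2c(c1)[C@H](CO[Si](C)(C)C(C)(C)C)[C@@H](c1ccc(OCc3ccccc3)c(OC)c1)O2 | intermediate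
29 | (4R)-4-({(2S,3R)-2-[4-(benzyloxy)-3-methoxyphenyl]-3-[(TBS-oxy)methyl]-7-methoxy-2,3-dihydro-1-benzofuran-5-yl}methyl)oxolan-2-one | O=C1OC[C@@H](C1)Cc1cc(OC)c2c(c1)[C@H](CO[Si](C)(C)C(C)(C)C)[C@@H](c1ccc(OCc3ccccc3)c(OC)c1)O2 | intermediate
30 | lithium enolate of lactone 29 (formed in the flask, not isolated) | [Li]OC1=C[C@H](CO1)Cc1cc(OC)c2c(c1)[C@H](CO[Si](C)(C)C(C)(C)C)[C@@H](c1ccc(OCc3ccccc3)c(OC)c1)O2 | intermediate
31 | (3R,4R)-3-{4-(benzyloxy)-3-[(1S,2S)-1-[4-(benzyloxy)-3-methoxyphenyl]-1,3-bis(TBS-oxy)propan-2-yl]-5-methoxybenzyl}-4-({(2S,3R)-2-[4-(benzyloxy)-3-methoxyphenyl]-3-[(TBS-oxy)methyl]-7-methoxy-2,3-dihydro-1-benzofuran-5-yl}methyl)oxolan-2-one | COc1cc([C@@H](O[Si](C)(C)C(C)(C)C)[C@H](CO[Si](C)(C)C(C)(C)C)c2cc(C[C@H]3C(=O)OC[C@@H]3Cc3cc(OC)c4c(c3)[C@H](CO[Si](C)(C)C(C)(C)C)[C@@H](c3ccc(OCc5ccccc5)c(OC)c3)O4)cc(OC)c2OCc2ccccc2)ccc1OCc1ccccc1 | intermediate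
32 | (3R,4R)-3-{4-(benzyloxy)-3-[(1S,2S)-1-[4-(benzyloxy)-3-methoxyphenyl]-1,3-dihydroxypropan-2-yl]-5-methoxybenzyl}-4-({(2S,3R)-2-[4-(benzyloxy)-3-methoxyphenyl]-3-(hydroxymethyl)-7-methoxy-2,3-dihydro-1-benzofuran-5-yl}methyl)oxolan-2-one | COc1cc([C@@H](O)[C@H](CO)c2cc(C[C@H]3C(=O)OC[C@@H]3Cc3cc(OC)c4c(c3)[C@H](CO)[C@@H](c3ccc(OCc5ccccc5)c(OC)c3)O4)cc(OC)c2OCc2ccccc2)ccc1OCc1ccccc1 | intermediate
33 | (3R,4R)-3-{3-[(1S,2S)-1,3-dihydroxy-1-(4-hydroxy-3-methoxyphenyl)propan-2-yl]-4-hydroxy-5-methoxybenzyl}-4-{[(2S,3R)-2-(4-hydroxy-3-methoxyphenyl)-3-(hydroxymethyl)-7-methoxy-2,3-dihydro-1-benzofuran-5-yl]methyl}oxolan-2-one (CNP0186558.2) | COc1cc([C@@H](O)[C@H](CO)c2cc(C[C@H]3C(=O)OC[C@@H]3Cc3cc(OC)c4c(c3)[C@H](CO)[C@@H](c3ccc(O)c(OC)c3)O4)cc(OC)c2O)ccc1O | target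

## Step count and least certain steps

Total: 23 steps. Longest linear sequence: 15 steps (1 → 2 → 5 → 12 → 19 → 20 → 21 → 22 → 23 → 24 → 26 → 27 → 29 → 31 → 32 → 33; steps 1, 2, 6 and 12–23).

**Step 7 (key step; step 12 shares its fate).**
- What may go wrong: direct transfer of the alkenyl or aryl group from boron to palladium (Suzuki–Miyaura pathway) may outrun alkene binding, because the Z substituent and the ortho-benzyloxy group crowd the π-complex. β-Hydride or β-silyloxy elimination may overtake reductive elimination. Facial selectivity on a Z alkene may be eroded. Incomplete removal of bromide may slow the catalyst.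
- Fallback: sets out from 10 and returns at 14 (with the mirror-image auxiliary at 19), using an auxiliary-controlled anti-aldol reaction in place of the coupling.
  - Negishi-type coupling of 10 with the Reformatsky reagent BrZnCH2CO2t-Bu (Pd2(dba)3, 2-dicyclohexylphosphino-2',4',6'-triisopropylbiphenyl, THF) gives methyl 4-(benzyloxy)-3-(2-tert-butoxy-2-oxoethyl)-5-methoxybenzoate F1.
  - CF3CO2H in CH2Cl2 frees [2-(benzyloxy)-3-methoxy-5-(methoxycarbonyl)phenyl]acetic acid F2.
  - Pivaloyl chloride/Et3N and lithiated (4S)-4-benzyloxazolidin-2-one give the N-acyl oxazolidinone F3.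
  - The MgCl2-catalysed anti-aldol reaction (MgCl2, Et3N, Me3SiCl, EtOAc, then dilute acid) with commercial 4-(benzyloxy)-3-methoxybenzaldehyde gives the (2R,3S) anti-aldol adduct F4.
  - NaBH4 in THF/H2O removes the auxiliary reductively and spares the aryl ester, giving methyl 4-(benzyloxy)-3-[(1S,2S)-1-[4-(benzyloxy)-3-methoxyphenyl]-1,3-dihydroxypropan-2-yl]-5-methoxybenzoate F5.
  - TBSCl/imidazole silylates the primary hydroxyl selectively to give 14.

**Step 2.**
- What may go wrong: erosion of the Z geometry by rhodium hydride isomerisation, competing ordinary syn-hydroboration, or incomplete exchange of catechol for the hindered diol.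
- Fallback: sets out from 3 and returns at 5. Lithiation of 3 (n-BuLi, THF, −78 °C), borylation with B(Oi-Pr)3, acidification with HCl in Et2O and addition of diol 2 give 3-(TBS-oxy)prop-1-ynylboronic acid cis-1,2-dimethylacenaphthene-1,2-diyl ester F6. Semihydrogenation over Pd/CaCO3 poisoned with Pb(OAc)2 and quinoline adds hydrogen syn and gives 5.

**Step 14.**
- What may go wrong: loss of the primary silyl ether under acid, or capture of the quinone methide by a second molecule (oligomers) in place of the ring B phenol.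
- Fallback: sets out from 20 and returns at 21 with no new compound (F0). Mitsunobu closure (PPh3, diisopropyl azodicarboxylate, THF, 0 °C): the ring B phenol displaces the activated benzylic oxygen with inversion, which from the anti diol gives the same trans ring without acid.

**Step 21.**
- What may go wrong: the electron-rich benzylic bromide 17 may ionise and decompose before it is alkylated, or proton exchange between product and enolate may lead to double alkylation.
- Fallback: sets out from 16 and 29 and returns at 31.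
  - MnO2 oxidises 16 to 4-(benzyloxy)-3-[(1S,2S)-1-[4-(benzyloxy)-3-methoxyphenyl]-1,3-bis(TBS-oxy)propan-2-yl]-5-methoxybenzaldehyde F7.
  - Aldol condensation of 29 with F7 (KOt-Bu, THF, 0 °C to rt, loss of water by E1cB) gives the (E)-3-arylidene lactone F8.
  - Conjugate reduction (NaBH4, NiCl2·6H2O, MeOH/THF, 0 °C), which leaves benzyl ethers intact, gives mainly the (3S,4R) cis lactone F9 by protonation anti to the C4 substituent.
  - Equilibration with 1,8-diazabicyclo[5.4.0]undec-7-ene in toluene moves C3 to the more stable trans arrangement, 31.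

**Step 23 (the same concern applies to step 13).**
- What may go wrong: over-reduction, that is hydrogenolysis of the benzylic C1'–OH bond or of the C2–O bond of the dihydrobenzofuran once the phenols are free, or closure of the ring A phenol onto C1' if the catalyst carries traces of acid.
- Fallback: sets out from 31 and returns at 33 by reversing the order of deprotection. Hydrogenolysis of the fully silylated 31 (H2, Pd/C, EtOAc), where C1'–O is a bulky silyl ether, gives the triphenol tris-silyl ether F10. Et3N·3HF in THF then removes the silyl groups under nearly neutral conditions to give 33.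

## Further compounds

F1 | step 7 | methyl 4-(benzyloxy)-3-(2-tert-butoxy-2-oxoethyl)-5-methoxybenzoate | COC(=O)c1cc(OC)c(OCc2ccccc2)c(CC(=O)OC(C)(C)C)c1
F2 | step 7 | [2-(benzyloxy)-3-methoxy-5-(methoxycarbonyl)phenyl]acetic acid | COC(=O)c1cc(OC)c(OCc2ccccc2)c(CC(O)=O)c1
F3 | step 7 | methyl 4-(benzyloxy)-3-{2-[(4S)-4-benzyl-2-oxo-1,3-oxazolidin-3-yl]-2-oxoethyl}-5-methoxybenzoate | COC(=O)c1cc(OC)c(OCc2ccccc2)c(CC(=O)N2[C@@H](Cc3ccccc3)COC2=O)c1
F4 | step 7 | methyl 4-(benzyloxy)-3-{(2R,3S)-1-[(4S)-4-benzyl-2-oxo-1,3-oxazolidin-3-yl]-3-[4-(benzyloxy)-3-methoxyphenyl]-3-hydroxy-1-oxopropan-2-yl}-5-methoxybenzoate | COc1cc([C@@H](O)[C@H](C(=O)N3[C@@H](Cc4ccccc4)COC3=O)c2cc(C(=O)OC)cc(OC)c2OCc2ccccc2)ccc1OCc1ccccc1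
F5 | step 7 | methyl 4-(benzyloxy)-3-[(1S,2S)-1-[4-(benzyloxy)-3-methoxyphenyl]-1,3-dihydroxypropan-2-yl]-5-methoxybenzoate | COc1cc([C@@H](O)[C@H](CO)c2cc(C(=O)OC)cc(OC)c2OCc2ccccc2)ccc1OCc1ccccc1
F6 | step 2 | 3-(TBS-oxy)prop-1-ynylboronic acid cis-1,2-dimethylacenaphthene-1,2-diyl ester | CC(C)(C)[Si](C)(C)OCC#CB1O[C@@]2(C)c3cccc4cccc(c34)[C@@]2(C)O1
F0 | step 14 | none | none
F7 | step 21 | 4-(benzyloxy)-3-[(1S,2S)-1-[4-(benzyloxy)-3-methoxyphenyl]-1,3-bis(TBS-oxy)propan-2-yl]-5-methoxybenzaldehyde | COc1cc([C@@H](O[Si](C)(C)C(C)(C)C)[C@H](CO[Si](C)(C)C(C)(C)C)c2cc(C=O)cc(OC)c2OCc2ccccc2)ccc1OCc1ccccc1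
F8 | step 21 | (3E,4R)-3-{4-(benzyloxy)-3-[(1S,2S)-1-[4-(benzyloxy)-3-methoxyphenyl]-1,3-bis(TBS-oxy)propan-2-yl]-5-methoxybenzylidene}-4-({(2S,3R)-2-[4-(benzyloxy)-3-methoxyphenyl]-3-[(TBS-oxy)methyl]-7-methoxy-2,3-dihydro-1-benzofuran-5-yl}methyl)oxolan-2-one | COc1cc([C@@H](O[Si](C)(C)C(C)(C)C)[C@H](CO[Si](C)(C)C(C)(C)C)c2cc(/C=C3/C(=O)OC[C@@H]3Cc3cc(OC)c4c(c3)[C@H](CO[Si](C)(C)C(C)(C)C)[C@@H](c3ccc(OCc5ccccc5)c(OC)c3)O4)cc(OC)c2OCc2ccccc2)ccc1OCc1ccccc1
F9 | step 21 | (3S,4R) cis epimer of lactone 31 | COc1cc([C@@H](O[Si](C)(C)C(C)(C)C)[C@H](CO[Si](C)(C)C(C)(C)C)c2cc(C[C@@H]3C(=O)OC[C@@H]3Cc3cc(OC)c4c(c3)[C@H](CO[Si](C)(C)C(C)(C)C)[C@@H](c3ccc(OCc5ccccc5)c(OC)c3)O4)cc(OC)c2OCc2ccccc2)ccc1OCc1ccccc1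
F10 | step 23 | (3R,4R)-3-{3-[(1S,2S)-1,3-bis(TBS-oxy)-1-(4-hydroxy-3-methoxyphenyl)propan-2-yl]-4-hydroxy-5-methoxybenzyl}-4-({(2S,3R)-3-[(TBS-oxy)methyl]-2-(4-hydroxy-3-methoxyphenyl)-7-methoxy-2,3-dihydro-1-benzofuran-5-yl}methyl)oxolan-2-one | COc1cc([C@@H](O[Si](C)(C)C(C)(C)C)[C@H](CO[Si](C)(C)C(C)(C)C)c2cc(C[C@H]3C(=O)OC[C@@H]3Cc3cc(OC)c4c(c3)[C@H](CO[Si](C)(C)C(C)(C)C)[C@@H](c3ccc(O)c(OC)c3)O4)cc(OC)c2O)ccc1O
A1 | alternative 1 | 3-{[(2S,3R)-2-(4-hydroxy-3-methoxyphenyl)-3-(hydroxymethyl)-7-methoxy-2,3-dihydro-1-benzofuran-5-yl]methyl}cyclobutan-1-one | O=C1CC(C1)Cc1cc(OC)c2c(c1)[C@H](CO)[C@@H](c1ccc(O)c(OC)c1)O2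
A2 | alternative 1 | (4R)-4-{[(2S,3R)-2-(4-hydroxy-3-methoxyphenyl)-3-(hydroxymethyl)-7-methoxy-2,3-dihydro-1-benzofuran-5-yl]methyl}oxolan-2-one | C1C(=O)OC[C@@H]1Cc1cc(OC)c2c(c1)[C@H](CO)[C@@H](c1ccc(O)c(OC)c1)O2
A3 | alternative 2 | 5-bromo-1-iodo-3-methoxy-2-{[(1S)-1-[4-(TBS-oxy)-3-methoxyphenyl]prop-2-en-1-yl]oxy}benzene | Brc1cc(OC)c(O[C@@H](C=C)c2ccc(O[Si](C)(C)C(C)(C)C)c(OC)c2)c(I)c1
A4 | alternative 2 | (2S,3R)-5-bromo-2-[4-(TBS-oxy)-3-methoxyphenyl]-7-methoxy-3-{[(2,2,6,6-tetramethylpiperidin-1-yl)oxy]methyl}-2,3-dihydro-1-benzofuran | Brc1cc(OC)c2c(c1)[C@H](CON1C(C)(C)CCCC1(C)C)[C@@H](c1ccc(O[Si](C)(C)C(C)(C)C)c(OC)c1)O2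
A5 | alternative 3 | (2R)-2-(5-bromo-2-hydroxy-3-methoxyphenyl)-3-(TBS-oxy)-1-(4-hydroxy-3-methoxyphenyl)propan-1-ol, both C1 epimers | COc1cc(C(O)[C@@H](CO[Si](C)(C)C(C)(C)C)c2cc(Br)cc(OC)c2O)ccc1O
A6 | alternative 3 | (2S,3R)-5-bromo-3-[(TBS-oxy)methyl]-2-(4-hydroxy-3-methoxyphenyl)-7-methoxy-2,3-dihydro-1-benzofuran | Brc1cc(OC)c2c(c1)[C@H](CO[Si](C)(C)C(C)(C)C)[C@@H](c1ccc(O)c(OC)c1)O2
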